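**Strategy.** The ten-membered carbocycle (ring B, C1–C10) is never closed directly. C3 and C4 are first linked through sulfur in an eleven-membered thiacycle, closed by thiolate S-alkylation. A Ramberg–Bäcklund reaction of the derived sulfone then expels SO2, contracting the ring by one atom and leaving the C3–C4 bond as the (3Z) double bond of the C3=C4–C5=C6 diene, the feature the key step exploits. Its precursor is a cyclic allylic sulfone bridging C3 and C4 that already carries ring A with the 13,14-epoxide, the C5=C6 olefin and O7/O8 tied as an acetal. The base-sensitive γ-lactone (intramolecular Reformatsky reaction) and both acetates follow the contraction.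

Key step: step 23

**Remarks on the chemistry.**
- Carbons keep their briarane numbers throughout: C1 is the quaternary carbon with Me-15, C2–C9 the chain, C10 the ring-fusion CH, C11–C14 the rest of ring A with Me-20 on C11, C16 the CH2O on C5, and C17/C18/C19 the lactone CH, its methyl and its C=O. Ring A is the cyclohexane, ring B the ten-membered carbocycle, and β is the face of Me-15.
- Compounds 1, 2 (dosed as cracked paraformaldehyde), 6, 8 and 19 are taken as commercial.
- Centres that are later destroyed or are inconsequential are carried as mixtures and drawn without configuration: the carbinol of 10, the lactol carbon of 18, the acetal carbon of 27–37 and the CHBr carbon of 39–42.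

## Route

Step 1
Reactants: 1 ethyl propiolate; 2 formaldehyde
Product: 3 ethyl (Z)-2-(hydroxymethyl)-3-iodoprop-2-enoate (iodine cis to the ester)
Conditions: MgI2, CH2Cl2, 0 °C → rt
Reagents that add atoms: magnesium iodide, [Mg+2].[I-].[I-]
Why: Iodo-aldol (halo Morita–Baylis–Hillman type) reaction in which iodide adds to the ynoate and the magnesium allenolate is trapped by formaldehyde, the chelated allenolate giving the isomer with iodine cis to the ester.

Step 2
Reactants: 3 ethyl (Z)-2-(hydroxymethyl)-3-iodoprop-2-enoate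
Product: 4 ethyl (Z)-3-iodo-2-[(triisopropylsilyloxy)methyl]prop-2-enoate
Conditions: TIPSCl, imidazole, CH2Cl2, 0 °C → rt
Reagents that add atoms: chlorotriisopropylsilane, CC(C)[Si](Cl)(C(C)C)C(C)C
Why: Standard silyl ether formation on the only hydroxyl; this oxygen becomes O16.

Step 3
Reactants: 4 ethyl (Z)-3-iodo-2-[(triisopropylsilyloxy)methyl]prop-2-enoate
Product: 5 (E)-3-iodo-2-[(triisopropylsilyloxy)methyl]prop-2-en-1-ol (iodine cis to CH2OH, the future C4)
Conditions: i-Bu2AlH (2.5 equiv), CH2Cl2, −78 °C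
Reagents that add atoms: none
Why: Hydride reduction of the enoate to the allylic alcohol at low temperature leaves the vinyl iodide and the olefin geometry untouched.

Step 4
Reactants: 6 pent-1-en-3-one
Product: 7 (Z)-triisopropyl(penta-1,3-dien-3-yloxy)silane
Conditions: TIPSOTf, Et3N, CH2Cl2, 0 °C
Reagents that add atoms: triisopropylsilyl trifluoromethanesulfonate, CC(C)[Si](OS(=O)(=O)C(F)(F)F)(C(C)C)C(C)C
Why: Soft enolisation and O-silylation of the ethyl ketone gives the 2-silyloxy diene as the (Z)-enol ether, with the methyl anti to the vinyl group, i.e. "outside" in the s-cis diene.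

Step 5
Reactants: 7 (Z)-triisopropyl(penta-1,3-dien-3-yloxy)silane; 8 ethyl (E)-3-methyl-4-oxobut-2-enoate
Product: 9 ethyl 6-formyl-2,6-dimethyl-3-(triisopropylsilyloxy)cyclohex-3-ene-1-carboxylate (ester, 2-Me and 6-Me all cis; formyl trans to the ester; these carbons are C10, C11 and C1)
Conditions: (R)-B-o-tolyl oxazaborolidine from α,α-diphenylprolinol·HNTf2 (20 mol %), CH2Cl2, −78 → −40 °C
Reagents that add atoms: none
Why: Catalytic enantioselective Diels–Alder reaction in which the nucleophilic diene terminus (C11) bonds to the enal β-carbon (C10) and the ester is endo (formyl exo, as usual for α-methyl enals), which places Me-15, the C10 ester and Me-20 cis and the formyl (C2) trans; the cationic oxazaborolidine binds the formyl group and selects the enal face (the (R)-catalyst is the one predicted by the formyl C–H···O model to give the shown enantiomer).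

Step 6
Reactants: 9 Diels–Alder adduct
Product: 10 ethyl 6-(2-chloro-1-hydroxyethyl)-2,6-dimethyl-3-(triisopropylsilyloxy)cyclohex-3-ene-1-carboxylate (both carbinol epimers)
Conditions: ICH2Cl, MeLi·LiBr, THF, −78 °C; AcOH at −78 °C
Reagents that add atoms: chloroiodomethane, ClCI
Why: Chloromethyllithium generated in the presence of the substrate adds to the non-enolisable neopentyl aldehyde much faster than to the ester, and the cold acidic quench prevents closure to the epoxide; the C2 mixture is levelled in the next two steps.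

Step 7
Reactants: 10 chlorohydrin mixture
Product: 11 ethyl 6-(chloroacetyl)-2,6-dimethyl-3-(triisopropylsilyloxy)cyclohex-3-ene-1-carboxylate
Conditions: Dess–Martin periodinane, NaHCO3, CH2Cl2, 0 °C → rt
Reagents that add atoms: none
Why: Buffered periodinane oxidation of the secondary alcohol to the α-chloro ketone tolerates the silyl enol ether and the ester.

Step 8
Reactants: 11 chloromethyl ketone
Product: 12 ethyl 6-[(1R)-2-chloro-1-hydroxyethyl]-2,6-dimethyl-3-(triisopropylsilyloxy)cyclohex-3-ene-1-carboxylate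
Conditions: (R)-2-methyl-CBS-oxazaborolidine (15 mol %), catecholborane, toluene, −78 °C
Reagents that add atoms: none
Why: Corey–Bakshi–Shibata reduction under catalyst control (tertiary-alkyl group large, CH2Cl small) sets the carbinol as (R), which is the 2S configuration of the target once C3 becomes olefinic; catecholborane at −78 °C does not touch the enol ether.

Step 9
Reactants: 12 (R)-chlorohydrin silyl enol ether
Product: 13 ethyl 6-[(1R)-2-chloro-1-hydroxyethyl]-2,6-dimethyl-3-oxocyclohex-4-ene-1-carboxylate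
Conditions: Pd(OAc)2 (1.1 equiv), MeCN, 40 °C
Reagents that add atoms: none
Why: Saegusa–Ito oxidation through the oxa-π-allylpalladium species with β-hydride loss from C14 gives the C13=C14 enone under neutral conditions, so the epimerisable C11 centre is kept.

Step 10
Reactants: 13 enone
Product: 15 2-[(1R)-2-chloro-1-hydroxyethyl]-2,8-dimethyl-6-oxabicyclo[3.2.1]oct-3-en-7-one (lactone from O12 to C9), via allylic alcohol 14 (not isolated)
Conditions: NaBH4, CeCl3·7H2O, MeOH, −78 °C; then PPTS (cat.), PhMe, 60 °C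
Reagents that add atoms: none
Why: Luche 1,2-reduction with hydride entering from the α face (anti to the axial C10 ester and the two β methyls) gives the 12β-alcohol, which is cis-1,3 to the ester and lactonises to the bridged lactone; only this epimer can lactonise, so the lactone also serves as proof and purification.

Step 11
Reactants: 15 bridged lactone
Product: 16 3,4-epoxy-2-[(1R)-2-chloro-1-hydroxyethyl]-2,8-dimethyl-6-oxabicyclo[3.2.1]octan-7-one (epoxide on the α face, syn to the hydroxyethyl chain)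
Conditions: VO(acac)2 (5 mol %), t-BuOOH, CH2Cl2, 0 °C → rt
Reagents that add atoms: tert-butyl hydroperoxide, CC(C)(C)OO
Why: Vanadium-catalysed hydroxyl-directed epoxidation in which the homoallylic C2–OH, held axially on the α face, delivers the peroxide to that face while the lactone bridge blocks the β face, giving the 13α,14α-epoxide.

Step 12
Reactants: 16 epoxy lactone
Product: 17 tert-butyldimethylsilyl ether of 16 at O2
Conditions: TBSOTf, 2,6-lutidine, CH2Cl2, −78 → 0 °C
Reagents that add atoms: tert-butyldimethylsilyl trifluoromethanesulfonate, CC(C)(C)[Si](C)(C)OS(=O)(=O)C(F)(F)F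
Why: Silyl triflate silylation of the hindered secondary alcohol under buffered conditions that the epoxide and lactone tolerate.

Step 13
Reactants: 17 silylated epoxy lactone
Product: 18 the corresponding lactol (7-hydroxy-6-oxabicyclo[3.2.1]octane; anomers)
Conditions: i-Bu2AlH (1.1 equiv), CH2Cl2, −78 °C
Reagents that add atoms: none
Why: Half-reduction of the lactone stops at the tetrahedral aluminium acetal at −78 °C, unmasking C9 at the aldehyde oxidation level.

Step 14
Reactants: 18 lactol; 19 allyl 4-methoxybenzyl ether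
Product: 21 ring-A diol with free 12β-OH and C10 side chain (9R)-CH(OH)–(8R)-CH(OPMB)–CH=CH2 (8,9-syn), via allylborane 20 (not isolated)
Conditions: 19, s-BuLi, THF, −78 °C; (−)-Ipc2BOMe; BF3·OEt2; then 18, −78 °C → rt; NaOH, H2O2
Reagents that add atoms: none
Why: Diisopinocampheylborane-mediated γ-alkoxyallylboration of the hydroxy-aldehyde form of the lactol through a Zimmerman–Traxler chair, in which the (Z)-γ-alkoxyallyl geometry gives the 8,9-syn relationship and the isopinocampheyl groups from (+)-α-pinene dictate the 9R configuration.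

Step 15
Reactants: 21 diol
Product: 22 9,12-bis(triethylsilyl) ether of 21
Conditions: TESOTf (2.5 equiv), 2,6-lutidine, CH2Cl2, −78 °C
Reagents that add atoms: triethylsilyl trifluoromethanesulfonate, CC[Si](CC)(CC)OS(=O)(=O)C(F)(F)F
Why: Both secondary hydroxyls are silylated in one operation; TES is chosen because it can later be removed in the presence of TBS and TIPS.

Step 16
Reactants: 22 bis-TES ether
Product: 24 C7 aldehyde (8-OPMB, 9-OTES), via secondary ozonide 23 (not isolated)
Conditions: O3, CH2Cl2, −78 °C; PPh3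
Reagents that add atoms: ozone, [O-][O+]=O
Why: Ozonolysis of the only C=C bond with reductive work-up gives the α-alkoxy aldehyde, which is used at once to avoid epimerisation at C8.

Step 17
Reactants: 24 C7 aldehyde; 5 (E)-3-iodo-2-[(triisopropylsilyloxy)methyl]prop-2-en-1-ol
Product: 26 C4,C7-diol with the C5=C6 olefin in place (C7 and C4 cis; 7,8-syn), via dilithio alkoxide-alkenyllithium 25 (not isolated)
Conditions: 5, t-BuLi (3.1 equiv), Et2O, −78 °C; MgBr2·OEt2; then 24, CH2Cl2, −78 °C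
Reagents that add atoms: none
Why: Iodine–lithium exchange with retention of olefin geometry, transmetallation to magnesium and Cram-chelate addition (magnesium bridging the aldehyde oxygen and the α-OPMB group) set C7 syn to C8, which is the configuration of C7 in the target.

Step 18
Reactants: 26 C4,C7-diol
Product: 27 O7,O8-(4-methoxybenzylidene) acetal (trans-dioxolane) with free C4–OH
Conditions: DDQ (1.2 equiv), 4 Å MS, CH2Cl2, −10 °C
Reagents that add atoms: none
Why: Anhydrous DDQ oxidation of the PMB ether to its oxocarbenium ion, trapped by the neighbouring C7–OH, ties O7 and O8 into an acetal, so that neither can act as a nucleophile or as a good leaving group in the sulfur chemistry that follows.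

Step 19
Reactants: 27 acetal alcohol
Product: 28 C3 thioacetate
Conditions: KSAc, NaI (cat.), DMF, 65 °C
Reagents that add atoms: potassium thioacetate, CC(=O)[S-].[K+]
Why: SN2 displacement of the primary chloride by thioacetate introduces the sulfur atom at C3; the β-branching only slows it, hence heat and iodide catalysis.

Step 20
Reactants: 28 C3 thioacetate
Product: 30 C4 allylic chloride, via allylic mesylate 29 (not isolated)
Conditions: MsCl, 2,4,6-collidine, LiCl, DMF, 0 °C
Reagents that add atoms: lithium chloride, [Li+].[Cl-]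
Why: Mesylation of the only free (primary allylic) hydroxyl and in situ chloride exchange give the allylic chloride by direct SN2 without allylic transposition or loss of olefin geometry.

Step 21
Reactants: 30 thioacetate allylic chloride
Product: 32 eleven-membered cyclic sulfide (S between C3 and C4), via free thiol 31 (not isolated)
Conditions: K2CO3, MeOH/THF (degassed), 0.002 M, 0 °C → rt
Reagents that add atoms: none
Why: Methanolysis of the thioacetate releases the thiolate, which closes the eleven-membered ring by intramolecular SN2 at the allylic chloride under high dilution; the trans-dioxolane and trans-disubstituted ring A pre-organise the chain.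

Step 22
Reactants: 32 cyclic sulfide
Product: 34 eleven-membered cyclic sulfone, via sulfoxide 33 (not isolated)
Conditions: (n-Pr4N)RuO4 (10 mol %), NMO, 4 Å MS, MeCN, rt
Reagents that add atoms: N-methylmorpholine N-oxide, C[N+]1([O-])CCOCC1
Why: Perruthenate-catalysed oxidation takes the sulfide through the sulfoxide to the sulfone without touching the trisubstituted olefin, the epoxide or the acetal, and no free hydroxyl is present.

Step 23
Reactants: 34 eleven-membered cyclic sulfone
Product: 37 ten-membered (3Z,5)-diene with O7/O8 acetal, via α-bromo sulfone 35 (not isolated), via episulfone 36 (not isolated)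
Conditions: CBr2F2, KOH/Al2O3, t-BuOH/CH2Cl2, 0 °C → rt
Reagents that add atoms: none
Why: KOH on alumina removes the more acidic allylic α-proton (C4) of the sulfone, the carbanion is brominated by CBr2F2 to 35, and a second deprotonation at C3 is followed by 1,3-displacement of bromide to give the thiirane 1,1-dioxide 36, which loses SO2 cheletropically to leave the C3=C4 double bond. The closest known reaction type is the Ramberg–Bäcklund ring contraction of cyclic sulfones with in situ halogenation, as used for strained medium-ring olefins and conjugated dienes. The only ring closed is the three-membered episulfone (3-exo-tet, carbanion on the C–Br carbon); the ten-membered carbocycle C1–C10 then arises from the eleven-membered thiacycle by loss of the sulfur atom. No stereocentre is formed; the olefin geometry is fixed at the episulfone, where cis fusion (hence 3Z) is favoured by the hydroxide conditions and by the strain a trans olefin would impose on a ten-membered ring that already holds the ring-cis C5=C6 olefin and the trans-fused ring A. The step needs bromination at C4 and not at C3 (secured by allylic acidity), ring closure faster than β-elimination of the C2 silyloxy group or vinylogous loss of O7 (secured by ether-type leaving groups and by the absence of the lactone and of any ester), and survival of the epoxide, acetal and silyl ethers, all stable to KOH/Al2O3.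

Step 24
Reactants: 37 diene acetal
Product: 38 C7 alcohol with C8 4-methoxybenzyl ether
Conditions: i-Bu2AlH, CH2Cl2, −78 → −20 °C
Reagents that add atoms: none
Why: Reductive opening of the benzylidene acetal, in which aluminium coordinates the less hindered allylic O7 and hydride delivery leaves the PMB group on the more hindered O8 (the other regioisomer would reach 41 by the same three operations in a different order).

Step 25
Reactants: 38 C7 alcohol
Product: 39 C7 2-bromopropanoate (epimers at CHBr)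
Conditions: 2-bromopropanoyl bromide, pyridine, DMAP (cat.), CH2Cl2, −20 °C
Reagents that add atoms: 2-bromopropanoyl bromide, CC(Br)C(Br)=O
Why: Acylation of the only free hydroxyl installs C17, C18 and C19 as the latent Reformatsky donor.

Step 26
Reactants: 39 bromopropanoate
Product: 40 C8 alcohol
Conditions: DDQ, CH2Cl2/pH 7 buffer, 0 °C
Reagents that add atoms: none
Why: Oxidative PMB cleavage under buffered conditions frees the C8 hydroxyl; the twisted medium-ring diene is a poor partner for DDQ and the silyl ethers are inert.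

Step 27
Reactants: 40 C8 alcohol
Product: 41 C8 ketone (α-acyloxy ketone)
Conditions: Dess–Martin periodinane, NaHCO3, CH2Cl2, 0 °C → rt
Reagents that add atoms: none
Why: Mild buffered oxidation of the secondary alcohol gives the ketone without enolising the acidic C7–H.

Step 28
Reactants: 41 C8 ketone
Product: 43 γ-lactone with tertiary 8-OH (9,12-bis-TES, 2-TBS, 16-TIPS), via zinc ester enolate 42 (not isolated)
Conditions: Zn (Me3SiCl-activated), THF, 0 → 25 °C
Reagents that add atoms: none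
Why: Intramolecular Reformatsky reaction (5-exo-trig) in which the zinc enolate, tethered through O7, adds to the C8 ketone so that the two ring-B arms (C6 and C9) sit trans on the new lactone and the C17 methyl sits anti to C9 (cis to 8-OH), the least congested chelated arrangement; C17 is epimerisable and the reversible zinc aldolate converges on this isomer.

Step 29
Reactants: 43 silylated lactone
Product: 44 9,12-diol (2-TBS, 16-TIPS retained)
Conditions: PPTS, MeOH/CH2Cl2, 0 °C → rt
Reagents that add atoms: none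
Why: Mild acidic methanolysis removes the two secondary TES ethers while the TBS and TIPS ethers survive.

Step 30
Reactants: 44 9,12-diol
Product: 45 9,12-diacetate
Conditions: Ac2O, pyridine, DMAP (cat.), CH2Cl2, 0 °C → rt
Reagents that add atoms: acetic anhydride, CC(=O)OC(C)=O
Why: Acetylation of the two secondary alcohols; the hindered tertiary 8-OH does not react under these conditions.

Step 31
Reactants: 45 9,12-diacetate
Product: 46 target
Conditions: HF·pyridine, pyridine, THF, 0 °C → rt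
Reagents that add atoms: none
Why: Buffered fluoride desilylation removes the TBS (O2) and TIPS (O16) groups without acyl migration or opening of the hindered epoxide.

## Compound list

1 | ethyl propiolate | C#CC(=O)OCC | starting material
2 | formaldehyde (used as paraformaldehyde) | C=O | starting material
3 | ethyl (Z)-2-(hydroxymethyl)-3-iodoprop-2-enoate | I/C=C(CO)\C(=O)OCC | intermediate
4 | ethyl (Z)-3-iodo-2-[(triisopropylsilyloxy)methyl]prop-2-enoate | I/C=C(CO[Si](C(C)C)(C(C)C)C(C)C)\C(=O)OCC | intermediate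
5 | (E)-3-iodo-2-[(triisopropylsilyloxy)methyl]prop-2-en-1-ol | I/C=C(CO[Si](C(C)C)(C(C)C)C(C)C)\CO | intermediate
6 | pent-1-en-3-one | C=CC(=O)CC | starting material
7 | (Z)-triisopropyl(penta-1,3-dien-3-yloxy)silane | C=C/C(O[Si](C(C)C)(C(C)C)C(C)C)=C/C | intermediate
8 | ethyl (E)-3-methyl-4-oxobut-2-enoate | CCOC(=O)/C=C(C)/C=O | starting material
9 | ethyl 6-formyl-2,6-dimethyl-3-(triisopropylsilyloxy)cyclohex-3-ene-1-carboxylate (ester and both methyls cis) | CC(C)[Si](C(C)C)(C(C)C)OC1=CC[C@](C)(C=O)[C@@H](C(=O)OCC)[C@H]1C | intermediate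
10 | ethyl 6-(2-chloro-1-hydroxyethyl)-2,6-dimethyl-3-(triisopropylsilyloxy)cyclohex-3-ene-1-carboxylate (carbinol epimers) | CC(C)[Si](C(C)C)(C(C)C)OC1=CC[C@](C)(C(O)CCl)[C@@H](C(=O)OCC)[C@H]1C | intermediate
11 | ethyl 6-(chloroacetyl)-2,6-dimethyl-3-(triisopropylsilyloxy)cyclohex-3-ene-1-carboxylate | CC(C)[Si](C(C)C)(C(C)C)OC1=CC[C@](C)(C(=O)CCl)[C@@H](C(=O)OCC)[C@H]1C | intermediate
12 | ethyl 6-[(1R)-2-chloro-1-hydroxyethyl]-2,6-dimethyl-3-(triisopropylsilyloxy)cyclohex-3-ene-1-carboxylate | CC(C)[Si](C(C)C)(C(C)C)OC1=CC[C@](C)([C@@H](O)CCl)[C@@H](C(=O)OCC)[C@H]1C | intermediate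
13 | ethyl 6-[(1R)-2-chloro-1-hydroxyethyl]-2,6-dimethyl-3-oxocyclohex-4-ene-1-carboxylate | O=C1C=C[C@](C)([C@@H](O)CCl)[C@@H](C(=O)OCC)[C@H]1C | intermediate
14 | ethyl 6-[(1R)-2-chloro-1-hydroxyethyl]-3-hydroxy-2,6-dimethylcyclohex-4-ene-1-carboxylate (3-OH cis to 2-Me and ester) | O[C@H]1C=C[C@](C)([C@@H](O)CCl)[C@@H](C(=O)OCC)[C@H]1C | intermediate
15 | 2-[(1R)-2-chloro-1-hydroxyethyl]-2,8-dimethyl-6-oxabicyclo[3.2.1]oct-3-en-7-one | O=C1O[C@H]2C=C[C@@]([C@@H](O)CCl)(C)[C@@H]1[C@H]2C | intermediate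
16 | 3,4-epoxy-2-[(1R)-2-chloro-1-hydroxyethyl]-2,8-dimethyl-6-oxabicyclo[3.2.1]octan-7-one (epoxide syn to the side chain) | O=C1O[C@H]2[C@@H]3O[C@@H]3[C@@]([C@@H](O)CCl)(C)[C@@H]1[C@H]2C | intermediate
17 | O2-TBS ether of 16 | O=C1O[C@H]2[C@@H]3O[C@@H]3[C@@]([C@@H](O[Si](C)(C)C(C)(C)C)CCl)(C)[C@@H]1[C@H]2C | intermediate
18 | lactol of 17 (anomers) | OC1O[C@H]2[C@@H]3O[C@@H]3[C@@]([C@@H](O[Si](C)(C)C(C)(C)C)CCl)(C)[C@@H]1[C@H]2C | intermediate
19 | allyl 4-methoxybenzyl ether | C=CCOCc1ccc(OC)cc1 | starting material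
20 | (Z)-[3-(4-methoxybenzyloxy)allyl]diisopinocampheylborane | COc1ccc(CO/C=C\CB([C@@H]2C[C@@H]3C[C@H]([C@H]2C)C3(C)C)[C@@H]2C[C@@H]3C[C@H]([C@H]2C)C3(C)C)cc1 | intermediate
21 | ring-A 9,12-diol: 13α,14α-epoxide, C1 chain (R)-CH(OTBS)CH2Cl, C10 chain (9R)-CH(OH)–(8R)-CH(OPMB)–CH=CH2 | O[C@@H]1[C@H](C)[C@H]([C@@H](O)[C@H](OCc3ccc(OC)cc3)C=C)[C@]([C@@H](O[Si](C)(C)C(C)(C)C)CCl)(C)[C@H]2O[C@@H]12 | intermediate
22 | 9,12-bis-TES ether of 21 | CC[Si](CC)(CC)O[C@@H]1[C@H](C)[C@H]([C@@H](O[Si](CC)(CC)CC)[C@H](OCc3ccc(OC)cc3)C=C)[C@]([C@@H](O[Si](C)(C)C(C)(C)C)CCl)(C)[C@H]2O[C@@H]12 | intermediate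
23 | secondary ozonide of 22 | CC[Si](CC)(CC)O[C@@H]1[C@H](C)[C@H]([C@@H](O[Si](CC)(CC)CC)[C@H](OCc3ccc(OC)cc3)C3OCOO3)[C@]([C@@H](O[Si](C)(C)C(C)(C)C)CCl)(C)[C@H]2O[C@@H]12 | intermediate
24 | C7 aldehyde (8-OPMB, 9,12-bis-OTES) | CC[Si](CC)(CC)O[C@@H]1[C@H](C)[C@H]([C@@H](O[Si](CC)(CC)CC)[C@H](OCc3ccc(OC)cc3)C=O)[C@]([C@@H](O[Si](C)(C)C(C)(C)C)CCl)(C)[C@H]2O[C@@H]12 | intermediate
25 | dilithio derivative of 5 (O-lithium, C-lithium) | [Li]/C=C(CO[Si](C(C)C)(C(C)C)C(C)C)\CO[Li] | intermediate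
26 | C4,C7-diol (7,8-syn; C7 and C4 cis on C5=C6) | CC[Si](CC)(CC)O[C@@H]1[C@H](C)[C@H]([C@@H](O[Si](CC)(CC)CC)[C@H](OCc3ccc(OC)cc3)[C@@H](O)/C=C(CO[Si](C(C)C)(C(C)C)C(C)C)\CO)[C@]([C@@H](O[Si](C)(C)C(C)(C)C)CCl)(C)[C@H]2O[C@@H]12 | intermediate
27 | O7,O8-(4-methoxybenzylidene) acetal with free C4–OH | CC[Si](CC)(CC)O[C@@H]1[C@H](C)[C@H]([C@@H](O[Si](CC)(CC)CC)[C@@H]3OC(c4ccc(OC)cc4)O[C@H]3/C=C(CO[Si](C(C)C)(C(C)C)C(C)C)\CO)[C@]([C@@H](O[Si](C)(C)C(C)(C)C)CCl)(C)[C@H]2O[C@@H]12 | intermediate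
28 | C3 thioacetate | CC[Si](CC)(CC)O[C@@H]1[C@H](C)[C@H]([C@@H](O[Si](CC)(CC)CC)[C@@H]3OC(c4ccc(OC)cc4)O[C@H]3/C=C(CO[Si](C(C)C)(C(C)C)C(C)C)\CO)[C@]([C@@H](O[Si](C)(C)C(C)(C)C)CSC(C)=O)(C)[C@H]2O[C@@H]12 | intermediate
29 | C4 allylic mesylate | CC[Si](CC)(CC)O[C@@H]1[C@H](C)[C@H]([C@@H](O[Si](CC)(CC)CC)[C@@H]3OC(c4ccc(OC)cc4)O[C@H]3/C=C(CO[Si](C(C)C)(C(C)C)C(C)C)\COS(C)(=O)=O)[C@]([C@@H](O[Si](C)(C)C(C)(C)C)CSC(C)=O)(C)[C@H]2O[C@@H]12 | intermediate
30 | C4 allylic chloride, C3 thioacetate | CC[Si](CC)(CC)O[C@@H]1[C@H](C)[C@H]([C@@H](O[Si](CC)(CC)CC)[C@@H]3OC(c4ccc(OC)cc4)O[C@H]3/C=C(CO[Si](C(C)C)(C(C)C)C(C)C)\CCl)[C@]([C@@H](O[Si](C)(C)C(C)(C)C)CSC(C)=O)(C)[C@H]2O[C@@H]12 | intermediate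
31 | C3 thiol, C4 allylic chloride | CC[Si](CC)(CC)O[C@@H]1[C@H](C)[C@H]([C@@H](O[Si](CC)(CC)CC)[C@@H]3OC(c4ccc(OC)cc4)O[C@H]3/C=C(CO[Si](C(C)C)(C(C)C)C(C)C)\CCl)[C@]([C@@H](O[Si](C)(C)C(C)(C)C)CS)(C)[C@H]2O[C@@H]12 | intermediate
32 | eleven-membered cyclic sulfide (S between C3 and C4) | CC[Si](CC)(CC)O[C@@H]1[C@H](C)[C@@H]2[C@@H](O[Si](CC)(CC)CC)[C@@H]3OC(c4ccc(OC)cc4)O[C@H]3/C=C(CO[Si](C(C)C)(C(C)C)C(C)C)\CSC[C@H](O[Si](C)(C)C(C)(C)C)[C@@]2(C)[C@H]2O[C@@H]12 | intermediate
33 | cyclic sulfoxide | CC[Si](CC)(CC)O[C@@H]1[C@H](C)[C@@H]2[C@@H](O[Si](CC)(CC)CC)[C@@H]3OC(c4ccc(OC)cc4)O[C@H]3/C=C(CO[Si](C(C)C)(C(C)C)C(C)C)\CS(=O)C[C@H](O[Si](C)(C)C(C)(C)C)[C@@]2(C)[C@H]2O[C@@H]12 | intermediate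
34 | eleven-membered cyclic sulfone | CC[Si](CC)(CC)O[C@@H]1[C@H](C)[C@@H]2[C@@H](O[Si](CC)(CC)CC)[C@@H]3OC(c4ccc(OC)cc4)O[C@H]3/C=C(CO[Si](C(C)C)(C(C)C)C(C)C)\CS(=O)(=O)C[C@H](O[Si](C)(C)C(C)(C)C)[C@@]2(C)[C@H]2O[C@@H]12 | intermediate
35 | C4 α-bromo sulfone | CC[Si](CC)(CC)O[C@@H]1[C@H](C)[C@@H]2[C@@H](O[Si](CC)(CC)CC)[C@@H]3OC(c4ccc(OC)cc4)O[C@H]3/C=C(CO[Si](C(C)C)(C(C)C)C(C)C)\C(Br)S(=O)(=O)C[C@H](O[Si](C)(C)C(C)(C)C)[C@@]2(C)[C@H]2O[C@@H]12 | intermediate
36 | C3,C4 episulfone (thiirane 1,1-dioxide) | CC[Si](CC)(CC)O[C@@H]1[C@H](C)[C@@H]2[C@@H](O[Si](CC)(CC)CC)[C@@H]3OC(c4ccc(OC)cc4)O[C@H]3/C=C(CO[Si](C(C)C)(C(C)C)C(C)C)\C5S(=O)(=O)C5[C@H](O[Si](C)(C)C(C)(C)C)[C@@]2(C)[C@H]2O[C@@H]12 | intermediate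
37 | ten-membered (3Z)-diene with O7,O8 acetal | CC[Si](CC)(CC)O[C@@H]1[C@H](C)[C@@H]2[C@@H](O[Si](CC)(CC)CC)[C@@H]3OC(c4ccc(OC)cc4)O[C@H]3/C=C(CO[Si](C(C)C)(C(C)C)C(C)C)\C=C/[C@H](O[Si](C)(C)C(C)(C)C)[C@@]2(C)[C@H]2O[C@@H]12 | intermediate
38 | C7 alcohol, C8 PMB ether | CC[Si](CC)(CC)O[C@@H]1[C@H](C)[C@@H]2[C@@H](O[Si](CC)(CC)CC)[C@H](OCc3ccc(OC)cc3)[C@@H](O)/C=C(CO[Si](C(C)C)(C(C)C)C(C)C)\C=C/[C@H](O[Si](C)(C)C(C)(C)C)[C@@]2(C)[C@H]2O[C@@H]12 | intermediate
39 | C7 2-bromopropanoate, C8 PMB ether | CC[Si](CC)(CC)O[C@@H]1[C@H](C)[C@@H]2[C@@H](O[Si](CC)(CC)CC)[C@H](OCc3ccc(OC)cc3)[C@@H](OC(=O)C(C)Br)/C=C(CO[Si](C(C)C)(C(C)C)C(C)C)\C=C/[C@H](O[Si](C)(C)C(C)(C)C)[C@@]2(C)[C@H]2O[C@@H]12 | intermediate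
40 | C7 2-bromopropanoate, C8 alcohol | CC[Si](CC)(CC)O[C@@H]1[C@H](C)[C@@H]2[C@@H](O[Si](CC)(CC)CC)[C@H](O)[C@@H](OC(=O)C(C)Br)/C=C(CO[Si](C(C)C)(C(C)C)C(C)C)\C=C/[C@H](O[Si](C)(C)C(C)(C)C)[C@@]2(C)[C@H]2O[C@@H]12 | intermediate
41 | C8 ketone with C7 2-bromopropanoate | CC[Si](CC)(CC)O[C@@H]1[C@H](C)[C@@H]2[C@@H](O[Si](CC)(CC)CC)C(=O)[C@@H](OC(=O)C(C)Br)/C=C(CO[Si](C(C)C)(C(C)C)C(C)C)\C=C/[C@H](O[Si](C)(C)C(C)(C)C)[C@@]2(C)[C@H]2O[C@@H]12 | intermediate
42 | zinc ester enolate (C-bound Reformatsky reagent) of 41 | CC[Si](CC)(CC)O[C@@H]1[C@H](C)[C@@H]2[C@@H](O[Si](CC)(CC)CC)C(=O)[C@@H](OC(=O)C(C)[Zn]Br)/C=C(CO[Si](C(C)C)(C(C)C)C(C)C)\C=C/[C@H](O[Si](C)(C)C(C)(C)C)[C@@]2(C)[C@H]2O[C@@H]12 | intermediate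
43 | γ-lactone with tertiary 8-OH; 9,12-bis-OTES, 2-OTBS, 16-OTIPS | CC[Si](CC)(CC)O[C@@H]1[C@H](C)[C@@H]2[C@@H](O[Si](CC)(CC)CC)[C@@]3(O)[C@H](/C=C(CO[Si](C(C)C)(C(C)C)C(C)C)\C=C/[C@H](O[Si](C)(C)C(C)(C)C)[C@@]2(C)[C@H]2O[C@@H]12)OC(=O)[C@@H]3C | intermediate
44 | 8,9,12-triol lactone; 2-OTBS, 16-OTIPS | O[C@@H]1[C@H](C)[C@@H]2[C@@H](O)[C@@]3(O)[C@H](/C=C(CO[Si](C(C)C)(C(C)C)C(C)C)\C=C/[C@H](O[Si](C)(C)C(C)(C)C)[C@@]2(C)[C@H]2O[C@@H]12)OC(=O)[C@@H]3C | intermediate
45 | 9,12-diacetate; 2-OTBS, 16-OTIPS | CC(=O)O[C@@H]1[C@H](C)[C@@H]2[C@@H](OC(C)=O)[C@@]3(O)[C@H](/C=C(CO[Si](C(C)C)(C(C)C)C(C)C)\C=C/[C@H](O[Si](C)(C)C(C)(C)C)[C@@]2(C)[C@H]2O[C@@H]12)OC(=O)[C@@H]3C | intermediate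
46 | target | CC(=O)O[C@@H]1[C@H](C)[C@@H]2[C@@H](OC(C)=O)[C@@]3(O)[C@H](/C=C(CO)\C=C/[C@H](O)[C@@]2(C)[C@H]2O[C@@H]12)OC(=O)[C@@H]3C | target

## Count and risks

Total step count: 31. Longest linear sequence: 28 steps (steps 4–31, from pent-1-en-3-one); the side branch to 5 is 3 steps.

Steps most likely to fail:

1. **Step 23 (ring contraction).** The C3 carbanion may expel the C2 silyloxy group before the 1,3-displacement, or the C4 allylic anion may expel O7 through the C5=C6 bond. Repeated bromination at C4 or formation of the trans olefin under the long exposure to hydroxide are further ways of loss. The fallback separates halogenation from carbanion formation. It sets out from sulfide 32: N-chlorosuccinimide (CCl4, 0 °C) chlorinates α to sulfur at the allylic carbon to give the C4 α-chloro sulfide F1. Buffered peroxymonosulfate oxidation gives the C4 α-chloro sulfone F2. Brief treatment with KOt-Bu in THF at −78 °C then effects the classical two-stage Ramberg–Bäcklund extrusion and returns to the route at diene 37.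

2. **Step 21 (eleven-membered ring closure).** Intermolecular S-alkylation may outrun the entropically costly ring closure and give dimers and oligomers, and the allylic chloride may be methanolysed. The fallback closes the ring through an S–S bond and then removes one sulfur. It sets out from 30: KSAc (DMF, rt) converts the allylic chloride into the bis(thioacetate) F3. K2CO3/MeOH frees the C3,C4-dithiol F4. Iodine at high dilution closes the twelve-membered cyclic disulfide F5. Tris(diethylamino)phosphine in benzene extrudes one sulfur atom (SN2 of the C3 thiolate at the allylic C4) and returns to the route at sulfide 32.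

3. **Step 5 (enantioselective Diels–Alder).** Face selectivity or endo/exo selectivity may be poor with the trisubstituted enal, and the acid catalyst may promote aldol-type addition of the silyl enol ether to the aldehyde. The fallback gives up catalyst control and resolves later. It sets out from 7 and 8: thermal cycloaddition (PhMe, 90 °C, BHT) gives racemic adduct, that is 9 together with the enantiomeric cycloadduct F6. Steps 6 and 7 carry both on through 10 and the enantiomeric chlorohydrins F7 to 11 and the enantiomeric chloromethyl ketone F8. Reduction with the (R)-CBS catalyst as in step 8 then gives 12 and the diastereomeric (R)-chlorohydrin of the enantiomeric ring F9. These are separated by chromatography, and the route is rejoined at 12.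

## Further compounds

F1 | step 23 | C4 α-chloro derivative of cyclic sulfide 32 | CC[Si](CC)(CC)O[C@@H]1[C@H](C)[C@@H]2[C@@H](O[Si](CC)(CC)CC)[C@@H]3OC(c4ccc(OC)cc4)O[C@H]3/C=C(CO[Si](C(C)C)(C(C)C)C(C)C)\C(Cl)SC[C@H](O[Si](C)(C)C(C)(C)C)[C@@]2(C)[C@H]2O[C@@H]12
F2 | step 23 | C4 α-chloro cyclic sulfone | CC[Si](CC)(CC)O[C@@H]1[C@H](C)[C@@H]2[C@@H](O[Si](CC)(CC)CC)[C@@H]3OC(c4ccc(OC)cc4)O[C@H]3/C=C(CO[Si](C(C)C)(C(C)C)C(C)C)\C(Cl)S(=O)(=O)C[C@H](O[Si](C)(C)C(C)(C)C)[C@@]2(C)[C@H]2O[C@@H]12
F3 | step 21 | C3,C4-bis(thioacetate) | CC[Si](CC)(CC)O[C@@H]1[C@H](C)[C@H]([C@@H](O[Si](CC)(CC)CC)[C@@H]3OC(c4ccc(OC)cc4)O[C@H]3/C=C(CO[Si](C(C)C)(C(C)C)C(C)C)\CSC(C)=O)[C@]([C@@H](O[Si](C)(C)C(C)(C)C)CSC(C)=O)(C)[C@H]2O[C@@H]12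
F4 | step 21 | C3,C4-dithiol | CC[Si](CC)(CC)O[C@@H]1[C@H](C)[C@H]([C@@H](O[Si](CC)(CC)CC)[C@@H]3OC(c4ccc(OC)cc4)O[C@H]3/C=C(CO[Si](C(C)C)(C(C)C)C(C)C)\CS)[C@]([C@@H](O[Si](C)(C)C(C)(C)C)CS)(C)[C@H]2O[C@@H]12
F5 | step 21 | twelve-membered cyclic disulfide | CC[Si](CC)(CC)O[C@@H]1[C@H](C)[C@@H]2[C@@H](O[Si](CC)(CC)CC)[C@@H]3OC(c4ccc(OC)cc4)O[C@H]3/C=C(CO[Si](C(C)C)(C(C)C)C(C)C)\CSSC[C@H](O[Si](C)(C)C(C)(C)C)[C@@]2(C)[C@H]2O[C@@H]12
F6 | step 5 | enantiomer of cycloadduct 9 | CC(C)[Si](C(C)C)(C(C)C)OC1=CC[C@@](C)(C=O)[C@H](C(=O)OCC)[C@@H]1C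
F7 | step 5 | enantiomeric chlorohydrins (carbinol epimers) corresponding to 10 | CC(C)[Si](C(C)C)(C(C)C)OC1=CC[C@@](C)(C(O)CCl)[C@H](C(=O)OCC)[C@@H]1C
F8 | step 5 | enantiomer of chloromethyl ketone 11 | CC(C)[Si](C(C)C)(C(C)C)OC1=CC[C@@](C)(C(=O)CCl)[C@H](C(=O)OCC)[C@@H]1C
F9 | step 5 | (R)-chlorohydrin on the enantiomeric ring (diastereomer of 12) | CC(C)[Si](C(C)C)(C(C)C)OC1=CC[C@@](C)([C@@H](O)CCl)[C@H](C(=O)OCC)[C@@H]1C
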